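The numbers are invented; the rest is arithmetic.

The Qe I charged stayed in the flask as Qe, Qa or Ej, so those three summed to 0.060 M, and each Ej used one Ek.

    Qe ⇌ Qa (K1 = 2.1, k1 = 0.053 min⁻¹)
    Xi → Ek (k2 = 0.017 min⁻¹)
    Qa + Ek → Ej (k3 = 0.26 M⁻¹ min⁻¹)
    2 Ek → Kj (k4 = 0.0073 M⁻¹ min⁻¹)

Qe 0.060 M; Xi 0.900 equiv; time 5.0 d

- which holds at 5.0 d: what has brought the reaction to rest, or that it has not come to rest (Xi has run out first / all of Qe has reacted / it is still moving / forward and back rates have come level)
- amount of Ej at 5.0 d, in percent of the Qe charged
- amount of Qa at 5.0 d, in percent of the Qe charged

- for a step with 2 of a species take k times the square, and two of it per event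
- the reaction counts as stopped when no species that holds the Qe changes by six tenths of a point or more over the second half of the time
- run time (flask): 5.0 d

I called [Qe] + [Qa] the pool. Its two members relax in 0.148 h, far shorter than 5.0 d, so I took a fixed part of the pool to stand as Qa. This pre-equilibrium share f, equal to K/(1 + K), was the rule I carried:

f = 0.677, and [Qa] = f × pool

Xi is the limiting reagent at 0.900 equiv, and its half-life of 0.68 h is far shorter than 5.0 d. So I expected it to run out first, with Ej at most 90.0%. But some Ek pairs into Kj. Counting two Ek per pairing, the rate of loss over the rate of use is 0.0829 × [Ek]/pool. I read that ratio with the pool half gone, counting Xi as Ek and taking the gap as the pool that Ek cannot reach: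

first round: gap 10.0%, ratio 0.800, Ej 84.0%

second round: gap 16.0%, ratio 0.681, Ej 84.9%, Qa 10.2%

The weak link was letting the halfway ratio stand for the whole run, since it starts from nothing and sinks again. I knew no shape for that curve, so I tried a mean of 0.667 of its top as a guess, and committed to Ej between the second round and this trial:

Ej 86.6%, Qa 9.07%

The forecast said Xi has run out first, with Ej 86.1% and Qa 9.4%: “The reaction stops because the reagent is spent.” Its Ej lay above my second round and below my trial.

The simulation gave Xi has run out first, with Ej 86.1% and Qa 9.42%.

In this flask, f on the pool that Ej left gives Qa 9.41%. In a neighbour flask with 0.540 equiv of Xi, which reached Ej 53.0%, it gives 31.8%, and that flask held Qa 31.9%. Qe still stood at 4.49% in the first flask because Qa falls back to Qe. Without that falling back, the same flask converted 100% of its Qe instead of 95.5%.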